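After 6.00 d the south-west run stands at 29.5% product and the south run at 14.8%, though the south-west run holds half the starting material of the south run.

| flask | starting material | solid reagent | initiator | remark | time |
|---|---|---|---|---|---|
| south | 1.5 M | 0.71 M | 150 mM | run made earlier |  |
| south-east | 1.5 M | 1.1 M | 150 mM | run made earlier |  |
| south-west | 0.75 M | 1.42 M | 150 mM | run made earlier |  |
| flask | 1.5 M | 1.42 M | 150 mM |  | 5.0 d |

| run | time / d | product / % | starting material / % |
|---|---|---|---|
| south | 0.417 | 0.2 | 99.3 |
| south | 1.25 | 3.8 | 96.8 |
| south | 2.00 | 4.7 | 95.6 |
| south | 3.00 | 6.9 | 91.7 |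
| south | 5.00 | 12.9 | 86.6 |
| south | 6.00 | 14.8 | 84.0 |
| south-east | 1.04 | 2.2 | 98.1 |
| south-east | 2.08 | 5.2 | 94.2 |
| south-east | 3.00 | 6.8 | 92.0 |
| south-east | 4.00 | 10.0 | 88.9 |
| south-east | 5.00 | 12.3 | 86.5 |
| south-east | 6.00 | 15.7 | 83.6 |
| south-west | 0.500 | 1.4 | 97.6 |
| south-west | 0.833 | 3.0 | 95.3 |
| south-west | 1.67 | 7.1 | 91.0 |
| south-west | 3.00 | 14.8 | 82.7 |
| south-west | 6.00 | 29.5 | 66.5 |

(standard deviation of a reading: 0.5 percentage points)

- as a solid, counted per litre of solution: solid reagent
- at the start none of the solid reagent is in solution

- the product standing at 5.0 d, as a percentage of the starting material charged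
- the change that raises the amount of product at 5.0 d, in percent of the starting material charged most ("none" if none brings more than 2 percentage points) (alpha / gamma / none)
- amount of product at 5.0 d, in percent of the starting material charged, after gamma

- alpha: doubling the solubility of the solid reagent, all else as stated
- gamma: doubling the dissolution coefficient of the solid reagent, all else as stated

So I stop reckoning in percent. From each last reading I take 0.0369 M d⁻¹ for the south-west run, the daily turnover: product made per litre per day, which is reading × c(starting material) / time. The other two runs follow.

south: 14.8% × 1.5 M / 6.00 d = 0.0370 M d⁻¹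

south-east: 15.7% × 1.5 M / 6.00 d = 0.0393 M d⁻¹

The turnover barely moves across these charges, so at this initiator charge the runs read as zero order in starting material and in solid reagent. The flask therefore follows by one division:

y = 0.0369 M d⁻¹ × 5.0 d / 1.5 M = 12.3%

The weak link is the line through zero, because the south run shows a reading of 0.2% at 0.417 d, below the 1.03% that the line gives. But the south and south-east runs have readings at the asked time and at the flask's c(starting material), 12.9% and 12.3%, with that lag inside them. Their mean is 12.6%, and I commit to that.

The forecast says 12.6%, names alpha as the best change and gives 13% after gamma, on the grounds that “The absolute rate is the same in all three runs”.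

The flask gives 12.4%. The best change is alpha, gaining 12 percentage points against 0.56 points for gamma, and gamma gives 13.0%.

    initiator → 2 initiating radical (k = 9.80 × 10⁻⁶ min⁻¹)
    starting material + initiating radical ⇌ chain carrier (K = 11000 M⁻¹, k = 3.60 × 10⁵ M⁻¹ min⁻¹)
    partner + chain carrier → product + initiating radical (k = 40000 M⁻¹ min⁻¹)
    2 chain carrier → ended chains A (k = 8.00 × 10⁸ M⁻¹ s⁻¹)
    2 initiating radical → ended chains B (k = 2.00 × 10⁶ M⁻¹ s⁻¹)
    solid reagent ⇌ partner, rate k6*(cs6 - [partner]) while solid is left; crystals form when [partner] > cs6 (solubility = 0.130 M, k = 0.00390 min⁻¹)

Behind the number, the flask keeps 78.2% of its solid reagent at 5.00 d, with partner at 0.123 M. The neighbouring flask holds 0.38 M of starting material, with the other charges and the time as in the flask. The same turnover over that charge gives 48.6%, and that neighbour flask stands at 49.0%. Its partner is also at 0.123 M, and 45.6% of its starting material is left.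

The runs were computed with constants of no real substance; the scatter is artificial.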